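The charge of this flask is framed by two ratios: coupling partner to starting material, 0.700, and protic impurity to starting material, 0.500.

common to all: initiator 3.2 mM

| flask | starting material | coupling partner | protic impurity | remark | time |
|---|---|---|---|---|---|
| theta | 0.050 M | 0.035 M | 0.025 M | run made earlier |  |
| eta | 0.050 M | 0.053 M | 0.025 M | run made earlier |  |
| dusk | 0.050 M | 0.0350 M | 0.0250 M | one stirred flow tank at steady state, fed with the mixture as stated, mean residence time 15 min |  |
| summer | 0.050 M | 0.0350 M (fed, over 12.0 min) | 0.0250 M | all but coupling partner at the start; coupling partner goes in evenly over 12.0 min, the run ends at 15 min | 15 min |
| dawn | 0.050 M (fed, over 12.0 min) | 0.0350 M | 0.0250 M | all but starting material at the start; starting material goes in evenly over 12.0 min, the run ends at 15 min | 15 min |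
| winter | 0.050 M | 0.0350 M | 0.0250 M | a closed flask charged with all of it at once and left for 15 min | 15 min |

- theta (time / min: target / %): 2.00: 27.5; 4.00: 41.4; 5.00: 44.8; 8.00: 51.1; 10.0: 51.7
- eta (time / s: target / %): 10.0: 4.4; 25.0: 10.4; 40.0: 14.8; 60.0: 21.9; 90.0: 29.0

(each reading ± 0.5 percentage points)

- the set-up with the highest amount of target at the outlet or at the end, in percent of the starting material put in ("none" if the first two lie within 2 percentage points) (dusk / summer / dawn / winter / none)
- amount of target at the outlet or at the end, in percent of the starting material put in, dusk
- amount of target at the outlet or at the end, in percent of the starting material put in, summer
- amount of target at the outlet or at the end, in percent of the starting material put in, dawn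
- amount of target at the outlet or at the end, in percent of the starting material put in, winter

- the stated concentrations are those of everything mixed, before any reaction; amounts are the same in each set-up
- the feed brings no volume worth counting
- the earlier runs were made in a closed, stirred flask

With the main step alone, starting material and coupling partner giving target one to one, the coupling partner is the limiting reagent and the ceiling is 70.0% of the starting material. The theta run, which has the charge of winter, reads 51.7% at 10.0 min, having gained 0.6 percentage points over its last interval, so its rise has slowed well short of that ceiling.

One more process is added here as this reckoning's own assumption: each protic impurity destroys one starting material. That leaves 50.0% of the charge, and this figure is called the spared share: the part of the starting material still there once each protic impurity has taken one. The theta reading lies 1.7 points above it.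

Then comes the rest, the initiator. The theta run made 8.08 target per initiator charged, so the target appears to come from a chain of repeated turnovers. Its pace in the theta run reads 6.88 mM min⁻¹ over the first 2.00 min. The eta run, with more coupling partner, goes faster. A slow chain races the impurity, and the small excess over the spared share is read as the target won in that race.

This reckoning therefore expects winter to stay near the theta reading and dusk a little under it, with some unreacted material leaving the tank. Summer should fall below the spared share, its starting material standing beside the impurity while the coupling partner is dosed. In dawn the feed of 4.17 mM min⁻¹ is slower than the pace, so dawn should rise above the spared share and come out best.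

The forecast differs, reasoning that “some partner is being lost”, and gives 40.5% for dusk, 44% for summer, 38% for dawn and 53% for winter, with winter best.

The flasks give 51.2% in dusk, 47.6% in summer, 55.3% in dawn and 51.4% in winter, so dawn is best.

    coupling partner + first chain carrier → target + second chain carrier (k = 2.90 × 10⁵ M⁻¹ s⁻¹)
    initiator → 2 initiating radical (k = 2.20 × 10⁻⁴ s⁻¹)
    starting material + second chain carrier → by-product + first chain carrier (k = 6.00 × 10⁵ M⁻¹ s⁻¹)
    first chain carrier → ended carrier (k = 91.0 s⁻¹)
    2 second chain carrier → ended chains (k = 1.30 × 10⁹ M⁻¹ s⁻¹)
    starting material + initiating radical → capped initiator + first chain carrier (k = 1.20 × 10⁶ M⁻¹ s⁻¹)
    starting material + protic impurity → quenched substrate (k = 0.640 M⁻¹ s⁻¹)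

Dawn ends 5.3 points above the spared share, and summer, the second flask, ends 2.4 points below it. Dusk ends 1.2 points above it, and a part of what the dusk tank lacks is due to the step from first chain carrier to ended carrier. With that step taken away, the dusk tank gives 64.2%, which is 13 points more and 27% of what is missing.

The numbers in the tables were generated by integration for substances that don't exist; noise was put on by code.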